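Starting material, target, isomer of the product and intermediate together keep the charge: the last row of the zeta run sums to 99.3%. With intermediate as a small term, a single correction turns what has reacted into target. The last epsilon reading gives 27.1% for the isomer's part of target plus isomer, the isomer share. With that share carried over as an estimate, target is reckoned as the reacted part of the charge times one minus the share.

| flask | starting material | reagent | temperature | remark | time |
|---|---|---|---|---|---|
| alpha | 0.10 M | 0.50 equiv | 22 °C | run made earlier |  |
| epsilon | 0.10 M | 0.75 equiv | 39 °C | run made earlier |  |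
| zeta | 0.050 M | 1 equiv | 22 °C | run made earlier |  |
| elm | 0.10 M | 1.00 equiv | 25 °C |  | 1.5 h |
| birch | 0.10 M | 1.00 equiv | 35 °C |  | 1.5 h |

| run | time / min | target / % | starting material / % | intermediate / % | isomer of the product / % |
|---|---|---|---|---|---|
| alpha | 25.0 | 25.0 | 72.9 | 0.5 | 2.5 |
| alpha | 50.0 | 39.3 | 53.7 | 0.8 | 7.1 |
| alpha | 60.0 | 38.8 | 50.6 | 2.2 | 8.5 |
| alpha | 90.0 | 35.5 | 48.5 | 1.8 | 12.4 |
| epsilon | 4.00 | 33.0 | 63.4 | 0.9 | 3.5 |
| epsilon | 8.00 | 47.9 | 43.4 | 0.7 | 8.9 |
| epsilon | 20.0 | 51.2 | 29.4 | 1.2 | 17.6 |
| epsilon | 50.0 | 52.7 | 25.9 | 2.9 | 19.6 |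
| zeta | 12.0 | 13.2 | 85.8 | 0 | 0.4 |
| zeta | 30.0 | 28.6 | 67.6 | 0.3 | 4.1 |
| zeta | 60.0 | 46.2 | 45.8 | 0.5 | 9.1 |
| zeta | 90.0 | 53.6 | 31.1 | 0 | 14.6 |

(each reading ± 0.5 percentage points)

- which of these there is most of at the end, counted by the starting material in it, elm (starting material / target / intermediate / isomer of the product)
- which of these there is most of at the end, counted by the starting material in it, birch (starting material / target / intermediate / isomer of the product)
- final amount of the leader among these, as a percentage of the starting material charged, in elm
- final amount of the leader among these, as a percentage of the starting material charged, in birch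

- the numbers in the tables scatter with a standard deviation of 0.5 percentage points

What would have to be true for target to lose? The isomer overtakes it once the share passes half, and the reading stands lower than that. Starting material overtakes it when the part left unreacted exceeds one minus the share over two minus the share, here 42.2%. The zeta run, with 1 equiv of reagent at 22 °C, holds 31.1% after 90.0 min, less than that. Early first-order constants read 0.0126 min⁻¹ in the alpha run at 0.10 M and 0.0131 min⁻¹ in the zeta run at 0.050 M, both at 22 °C.

Elm has the same equivalents and time at 25 °C, so my reckoning borrows the zeta leftover as an estimate and gives elm about 50.2% target. Birch, at 35 °C, taken with nothing left, gives 72.9%. In this reckoning target leads in both flasks.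

The forecast names target for elm at 60% and target for birch at 68%, higher than my figure for elm and lower than my figure for birch. Its ground: “Target reversibly isomerises”

Elm ends with target at 60.6%, birch with target at 67.1%.

    starting material ⇌ intermediate + leaving ligand (K = 0.00170 M, k = 3.30 × 10⁻⁴ s⁻¹, Ea = 100 kJ mol⁻¹, ΔH = −31.0 kJ mol⁻¹)
    reagent + intermediate → target (k = 6.40 M⁻¹ s⁻¹, Ea = 44.0 kJ mol⁻¹)
    reagent ⇌ dormant form (K = 2.90, k = 4.90 × 10⁻⁵ s⁻¹, Ea = 106 kJ mol⁻¹, ΔH = −46.0 kJ mol⁻¹)
    leaving ligand → by-product carried off (k = 1.70 × 10⁻⁴ s⁻¹, Ea = 87.0 kJ mol⁻¹)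
    target ⇌ isomer of the product (K = 0.450, k = 2.00 × 10⁻⁴ s⁻¹, Ea = 86.0 kJ mol⁻¹, ΔH = −12.0 kJ mol⁻¹)
    (constants at 25 °C)

At 0.446 h elm makes target 3.95 times faster than it uses it up, each step taken net. Elm's 18.4% of starting material lies below 42.2%, and with the share it gives 59.5% target. A repeat of elm at 10 °C keeps 81.0% of starting material, more than 42.2%, and there starting material leads, with target at 17.5%.

The data were computed for substances that don't exist, and the scatter is random.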